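**Retrosynthetic overview**
1. Target ⇐ drim-7-ene-1β,11,12-triol: esterify O-1 with TBS-protected p-coumaric acid, oxidise C11/C12 to the dialdehyde, free the phenol.
2. Triol ⇐ 1-oxo-drim-7-ene-11,12-diester; ring B is closed last by ring-closing metathesis (C7=C8) between a C5 allyl group and a C10-bound α-methylene succinate.
3. Quaternary C10 ⇐ enolate SN2′ alkylation anti to the C5 allyl group, which fixes the trans ring fusion.
4. C5 stereocentre and C10 methyl ⇐ enantioselective conjugate allylation/methylation of the C2v-symmetric 4,4-dimethylcyclohexa-2,5-dien-1-one (key step). Ring A is the dienone ring; its second enone arm blocks α′-enolisation and later becomes C2–C3.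

Assumption: 4,4-dimethylcyclohexa-2,5-dien-1-one is bought (otherwise one step, IBX, from 4,4-dimethylcyclohex-2-en-1-one).
Assumption: the catalyst antipode that gives the (5R) adduct in step 1 is identified in a pilot run.
Positions are given in drimane numbering (C1–C12).

**Step 1**
Reactants: 1 4,4-dimethylcyclohexa-2,5-dien-1-one; 2 allyltrimethylsilane
Product: 5 (5R,6R)-4,4,6-trimethyl-5-(prop-2-en-1-yl)cyclohex-2-en-1-one (allyl and methyl trans), via TMS dienol ether 3 (not isolated), via lithium enolate 4 (not isolated)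
Conditions: chiral imidodiphosphorimidate acid (IDPi, 3 mol%), toluene, −60 °C; then MeLi, THF, 0 °C; then MeI, DMPU, −78 → 0 °C
Reagents that add atoms: iodomethane, CI
Why: Proposed new method: the acid is silylated by 2, and the resulting silylium/chiral-anion pair O-silylates the dienone to a symmetric silyloxy-cyclohexadienyl cation whose two enone arms are homotopic, so the confined anion only has to shield one face while the allylsilane attacks the β-carbon and returns Me3Si+ (closest known: TiCl4-mediated Hosomi–Sakurai 1,4-allylation of cyclohexadienones and silylium/chiral-counteranion Mukaiyama–Michael reactions); the silyl enol ether then gives a regiodefined lithium enolate that is methylated at C10 anti to the allyl group.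

**Step 2**
Reactants: 6 dimethyl itaconate
Product: 8 dimethyl 2-(bromomethyl)fumarate [dimethyl (2Z)-2-(bromomethyl)but-2-enedioate], via dibromide 7 (not isolated)
Conditions: Br2, CH2Cl2, rt; then Et3N, Et2O, 0 °C → rt
Reagents that add atoms: bromine, BrBr
Why: Alkene bromination followed by E2 loss of HBr from the tertiary bromide towards the CH2CO2Me side gives the doubly activated allylic bromide (alkene geometry is irrelevant later).

**Step 3**
Reactants: 5 (5R,6R)-4,4,6-trimethyl-5-(prop-2-en-1-yl)cyclohex-2-en-1-one; 8 dimethyl 2-(bromomethyl)fumarate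
Product: 10 dimethyl 2-methylidene-3-[(1S,6S)-1,5,5-trimethyl-2-oxo-6-(prop-2-en-1-yl)cyclohex-3-en-1-yl]butanedioate (both epimers at the succinate CH, the future C9), via lithium enolate 9 (not isolated)
Conditions: LDA, THF, −78 → −20 °C; then 8, −78 → −40 °C
Reagents that add atoms: none
Why: The only enolisable position is C10 (C2 is vinylic), and the enolate adds to the fumarate carbon and expels bromide (SN2′, Michael addition–elimination) from the face anti to the C5 allyl group, so C9 ends trans to C6 and the methyl cis to it, which is the trans-decalin arrangement.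

**Step 4**
Reactants: 10 (as above)
Product: 12 dimethyl 1-oxodrim-7-ene-11,12-dioate (5α-H, 10β-Me; both C9 epimers), via dienone diester 11 (not isolated)
Conditions: Grubbs II (5 mol%), CH2Cl2 (5 mM), 40 °C; then H2 (5 bar), 25 °C
Reagents that add atoms: none
Why: Ring-closing metathesis of the allyl group with the 1,1-disubstituted acrylate closes ring B as the trisubstituted C7=C8 enoate, and the Ru–H formed under H2 then saturates the disubstituted enone C2=C3 faster than the trisubstituted enoate (tandem RCM–hydrogenation).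

**Step 5**
Reactants: 12 (as above)
Product: 14 dimethyl (1R,4aS,8aS)-5,5,8a-trimethyl-8-oxo-1,4,4a,5,6,7,8,8a-octahydronaphthalene-1,2-dicarboxylate (dimethyl 1-oxodrim-7-ene-11,12-dioate, 9α-H, 9β-CO2Me), via dilithium bis-enolate 13 (not isolated)
Conditions: LDA (2.5 equiv), THF–DMPU, −78 °C; then AcOH, −78 °C
Reagents that add atoms: none
Why: Kinetic protonation of the C11 ester dienolate occurs at C9 from the α-face, anti to the axial C10 methyl, giving the 9β-ester from both epimers (kinetic deconjugative protonation as used for drimene diesters), while the ketone enolate formed alongside simply reprotonates.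

**Step 6**
Reactants: 14 (as above)
Product: 15 drim-7-ene-1β,11,12-triol
Conditions: LiAlH4, THF, 0 °C
Reagents that add atoms: none
Why: Hydride reduction of both esters and of the C1 ketone, the latter by axial attack from the α-face opposite the angular methyl, gives the equatorial 1β-alcohol.

**Step 7**
Reactants: 15 drim-7-ene-1β,11,12-triol
Product: 16 11,12-bis(triethylsilyloxy)drim-7-en-1β-ol
Conditions: TESCl (2.1 equiv), imidazole, CH2Cl2, −40 → 0 °C
Reagents that add atoms: chlorotriethylsilane, CC[Si](Cl)(CC)CC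
Why: Silylation is selective for the two primary alcohols over the neopentyl secondary 1β-alcohol.

**Step 8**
Reactants: 17 p-coumaric acid [(E)-3-(4-hydroxyphenyl)prop-2-enoic acid]
Product: 19 (E)-3-[4-(tert-butyldimethylsilyloxy)phenyl]prop-2-enoic acid, via bis-silyl derivative 18 (not isolated)
Conditions: TBSCl (2.3 equiv), imidazole, DMF, rt; then AcOH–THF–H2O, rt
Reagents that add atoms: tert-butyl(chloro)dimethylsilane, CC(C)(C)[Si](C)(C)Cl
Why: Bis-silylation followed by selective hydrolysis of the labile silyl ester leaves the aryl TBS ether (protecting-group chemistry).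

**Step 9**
Reactants: 16 11,12-bis(triethylsilyloxy)drim-7-en-1β-ol; 19 (E)-3-[4-(tert-butyldimethylsilyloxy)phenyl]prop-2-enoic acid
Product: 21 11,12-bis(triethylsilyloxy)drim-7-en-1β-yl (E)-3-[4-(tert-butyldimethylsilyloxy)phenyl]prop-2-enoate, via mixed anhydride 20 (not isolated)
Conditions: 2,4,6-trichlorobenzoyl chloride, Et3N, toluene, rt; then 16, DMAP, 60 °C
Reagents that add atoms: none
Why: Yamaguchi esterification; DMAP attacks the less hindered cinnamoyl carbonyl of the mixed anhydride and the acylpyridinium acylates the hindered 1β-alcohol with retention at C1.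

**Step 10**
Reactants: 21 (as above)
Product: 23 1β-[(E)-4-(tert-butyldimethylsilyloxy)cinnamoyloxy]drim-7-ene-11,12-dial, via bis-alkoxysulfonium salt 22 (not isolated)
Conditions: (COCl)2, DMSO, CH2Cl2, −78 → −35 °C; then Et3N, −78 → −20 °C
Reagents that add atoms: none
Why: Swern oxidation carried out directly on the primary triethylsilyl ethers (activated DMSO displaces the silyl group) gives both aldehydes at low temperature, the conditions under which the epimerisable C9 of polygodial-type dialdehydes survives.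

**Step 11**
Reactants: 23 (as above)
Product: 24 (1R,4aS,8R,8aS)-1,2-diformyl-5,5,8a-trimethyl-1,4,4a,5,6,7,8,8a-octahydronaphthalen-8-yl (2E)-3-(4-hydroxyphenyl)prop-2-enoate (target, 1β-(E)-p-coumaroyloxypolygodial)
Conditions: HF·pyridine, pyridine–THF, 0 °C
Reagents that add atoms: none
Why: Fluoride cleavage of the aryl silyl ether under buffered, non-basic conditions leaves the ester, the enal and the C9 stereocentre untouched.

**Compound list**
1 | 4,4-dimethylcyclohexa-2,5-dien-1-one | CC1(C)C=CC(=O)C=C1 | starting material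
2 | allyltrimethylsilane | C=CC[Si](C)(C)C | starting material
3 | trimethyl{[(6R)-5,5-dimethyl-6-(prop-2-en-1-yl)cyclohexa-1,3-dien-2-yl]oxy}silane | C[Si](C)(C)OC1=C[C@@H](CC=C)C(C)(C)C=C1 | intermediate
4 | lithium (6R)-5,5-dimethyl-6-(prop-2-en-1-yl)cyclohexa-1,3-dien-2-olate | [Li]OC1=C[C@@H](CC=C)C(C)(C)C=C1 | intermediate
5 | (5R,6R)-4,4,6-trimethyl-5-(prop-2-en-1-yl)cyclohex-2-en-1-one | CC1(C)C=CC(=O)[C@H](C)[C@H]1CC=C | intermediate
6 | dimethyl itaconate | C=C(CC(=O)OC)C(=O)OC | starting material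
7 | dimethyl 2-bromo-2-(bromomethyl)butanedioate (racemic) | COC(=O)CC(Br)(CBr)C(=O)OC | intermediate
8 | dimethyl 2-(bromomethyl)fumarate | COC(=O)/C=C(\CBr)C(=O)OC | intermediate
9 | lithium (6S)-1,5,5-trimethyl-6-(prop-2-en-1-yl)cyclohexa-1,3-dien-2-olate | [Li]OC1=C(C)[C@@H](CC=C)C(C)(C)C=C1 | intermediate
10 | dimethyl 2-methylidene-3-[(1S,6S)-1,5,5-trimethyl-2-oxo-6-(prop-2-en-1-yl)cyclohex-3-en-1-yl]butanedioate (both C3 epimers) | CC1(C)C=CC(=O)[C@](C)(C(C(=O)OC)C(=C)C(=O)OC)[C@H]1CC=C | intermediate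
11 | dimethyl 1-oxodrima-2,7-diene-11,12-dioate (5α-H, 10β-Me, both C9 epimers) | CC1(C)C=CC(=O)[C@]2(C)C(C(=O)OC)C(C(=O)OC)=CC[C@@H]12 | intermediate
12 | dimethyl 1-oxodrim-7-ene-11,12-dioate (5α-H, 10β-Me, both C9 epimers) | CC1(C)CCC(=O)[C@]2(C)C(C(=O)OC)C(C(=O)OC)=CC[C@@H]12 | intermediate
13 | dilithium bis-enolate of 12 (C1 ketone enolate and C11 ester dienolate) | CC1(C)CC=C(O[Li])[C@]2(C)C(=C(O[Li])OC)C(C(=O)OC)=CC[C@@H]12 | intermediate
14 | dimethyl (1R,4aS,8aS)-5,5,8a-trimethyl-8-oxo-1,4,4a,5,6,7,8,8a-octahydronaphthalene-1,2-dicarboxylate (9α-H) | CC1(C)CCC(=O)[C@]2(C)[C@@H](C(=O)OC)C(C(=O)OC)=CC[C@@H]12 | intermediate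
15 | drim-7-ene-1β,11,12-triol | CC1(C)CC[C@@H](O)[C@]2(C)[C@@H](CO)C(CO)=CC[C@@H]12 | intermediate
16 | 11,12-bis(triethylsilyloxy)drim-7-en-1β-ol | CC1(C)CC[C@@H](O)[C@]2(C)[C@@H](CO[Si](CC)(CC)CC)C(CO[Si](CC)(CC)CC)=CC[C@@H]12 | intermediate
17 | p-coumaric acid | OC(=O)/C=C/c1ccc(O)cc1 | starting material
18 | tert-butyldimethylsilyl (E)-3-[4-(tert-butyldimethylsilyloxy)phenyl]prop-2-enoate | CC(C)(C)[Si](C)(C)OC(=O)/C=C/c1ccc(O[Si](C)(C)C(C)(C)C)cc1 | intermediate
19 | (E)-3-[4-(tert-butyldimethylsilyloxy)phenyl]prop-2-enoic acid | OC(=O)/C=C/c1ccc(O[Si](C)(C)C(C)(C)C)cc1 | intermediate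
20 | (E)-3-[4-(tert-butyldimethylsilyloxy)phenyl]prop-2-enoic 2,4,6-trichlorobenzoic anhydride | O=C(/C=C/c1ccc(O[Si](C)(C)C(C)(C)C)cc1)OC(=O)c1c(Cl)cc(Cl)cc1Cl | intermediate
21 | 11,12-bis(triethylsilyloxy)drim-7-en-1β-yl (E)-3-[4-(tert-butyldimethylsilyloxy)phenyl]prop-2-enoate | CC1(C)CC[C@@H](OC(=O)/C=C/c2ccc(O[Si](C)(C)C(C)(C)C)cc2)[C@]2(C)[C@@H](CO[Si](CC)(CC)CC)C(CO[Si](CC)(CC)CC)=CC[C@@H]12 | intermediate
22 | 11,12-bis(dimethylsulfonio-oxy) derivative of 21, dichloride | CC1(C)CC[C@@H](OC(=O)/C=C/c2ccc(O[Si](C)(C)C(C)(C)C)cc2)[C@]2(C)[C@@H](CO[S+](C)C)C(CO[S+](C)C)=CC[C@@H]12.[Cl-].[Cl-] | intermediate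
23 | 1β-[(E)-4-(tert-butyldimethylsilyloxy)cinnamoyloxy]drim-7-ene-11,12-dial | CC1(C)CC[C@@H](OC(=O)/C=C/c2ccc(O[Si](C)(C)C(C)(C)C)cc2)[C@]2(C)[C@@H](C=O)C(C=O)=CC[C@@H]12 | intermediate
24 | (1R,4aS,8R,8aS)-1,2-diformyl-5,5,8a-trimethyl-1,4,4a,5,6,7,8,8a-octahydronaphthalen-8-yl (2E)-3-(4-hydroxyphenyl)prop-2-enoate | CC1(C)CC[C@@H](OC(=O)/C=C/c2ccc(O)cc2)[C@]2(C)[C@@H](C=O)C(C=O)=CC[C@@H]12 | target

**Step count**
Total steps: 11. Longest linear sequence: 9 (steps 1, 3, 4, 5, 6, 7, 9, 10, 11).

**Three steps most likely to fail, with fallbacks**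

Step 1 (enantioselective conjugate allylation; the catalytic asymmetric version is untested, and a racemic silyl-cation pathway could erode the ee). The fallback sets out from 1 and uses established copper chemistry with a non-allylic nucleophile. Cu-catalysed asymmetric conjugate addition of but-3-enylmagnesium bromide (CuBr·SMe2, ferrocenyl diphosphine, t-BuOMe, −78 °C), with the magnesium enolate trapped by MeI/DMPU, gives (5R,6R)-5-(but-3-en-1-yl)-4,4,6-trimethylcyclohex-2-en-1-one F1. A one-position olefin migration with a ruthenium hydride (Grubbs II plus vinyloxytrimethylsilane) gives (5R,6R)-5-[(2E)-but-2-en-1-yl]-4,4,6-trimethylcyclohex-2-en-1-one F2. Alkylation with 8 as in step 3 gives the crotyl analogue of 10, dimethyl 2-[(1S,6S)-6-[(2E)-but-2-en-1-yl]-1,5,5-trimethyl-2-oxocyclohex-3-en-1-yl]-3-methylidenebutanedioate F3. Its ring-closing metathesis and hydrogenation under the step 4 conditions rejoin the route at 12.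

Step 3 (SN2′ versus direct SN2 at CH2Br, and bond formation between a quaternary and a tertiary carbon). The fallback sets out from 5 and removes the regiochemical ambiguity. The lithium enolate of 5 is added to dimethyl maleate (Michael addition only) to give dimethyl 2-[(1S,6S)-1,5,5-trimethyl-2-oxo-6-(prop-2-en-1-yl)cyclohex-3-en-1-yl]butanedioate F4. LDA deprotonates the unhindered CH2CO2Me (the ketone cannot enolise), and Eschenmoser's salt gives the Mannich base dimethyl 2-[(dimethylamino)methyl]-3-[(1S,6S)-1,5,5-trimethyl-2-oxo-6-(prop-2-en-1-yl)cyclohex-3-en-1-yl]butanedioate F5. Quaternisation with MeI gives the trimethylammonium iodide F6, and DBU-induced elimination returns to the route at 10.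

Step 5 (kinetic protonation at C9; competing γ-deprotonation at C6 or poor facial selectivity would leave the wrong epimer). The fallback sets out from 12 and uses thermodynamic relay from O-1. NaBH4 (MeOH, 0 °C) reduces only the ketone to dimethyl 1β-hydroxydrim-7-ene-11,12-dioate F7 (both C9 epimers). DBU in toluene at 80 °C equilibrates C9, and only the 9β-ester can reach the peri 1β-hydroxyl, so the material is drained into the γ-lactone methyl 11-oxo-1β,11-epoxydrim-7-en-12-oate F8. LiAlH4 reduction of the lactone and the remaining ester rejoins the route at 15.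

**Further compounds**
F1 | step 1 | (5R,6R)-5-(but-3-en-1-yl)-4,4,6-trimethylcyclohex-2-en-1-one | CC1(C)C=CC(=O)[C@H](C)[C@H]1CCC=C
F2 | step 1 | (5R,6R)-5-[(2E)-but-2-en-1-yl]-4,4,6-trimethylcyclohex-2-en-1-one | CC1(C)C=CC(=O)[C@H](C)[C@H]1C/C=C/C
F3 | step 1 | dimethyl 2-[(1S,6S)-6-[(2E)-but-2-en-1-yl]-1,5,5-trimethyl-2-oxocyclohex-3-en-1-yl]-3-methylidenebutanedioate | CC1(C)C=CC(=O)[C@](C)(C(C(=O)OC)C(=C)C(=O)OC)[C@H]1C/C=C/C
F4 | step 3 | dimethyl 2-[(1S,6S)-1,5,5-trimethyl-2-oxo-6-(prop-2-en-1-yl)cyclohex-3-en-1-yl]butanedioate | CC1(C)C=CC(=O)[C@](C)(C(C(=O)OC)CC(=O)OC)[C@H]1CC=C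
F5 | step 3 | dimethyl 2-[(dimethylamino)methyl]-3-[(1S,6S)-1,5,5-trimethyl-2-oxo-6-(prop-2-en-1-yl)cyclohex-3-en-1-yl]butanedioate | CC1(C)C=CC(=O)[C@](C)(C(C(=O)OC)C(CN(C)C)C(=O)OC)[C@H]1CC=C
F6 | step 3 | trimethylammonium iodide of F5 | CC1(C)C=CC(=O)[C@](C)(C(C(=O)OC)C(C[N+](C)(C)C)C(=O)OC)[C@H]1CC=C.[I-]
F7 | step 5 | dimethyl 1β-hydroxydrim-7-ene-11,12-dioate (both C9 epimers) | CC1(C)CC[C@@H](O)[C@]2(C)C(C(=O)OC)C(C(=O)OC)=CC[C@@H]12
F8 | step 5 | methyl 11-oxo-1β,11-epoxydrim-7-en-12-oate (1β,11-γ-lactone, 9α-H) | CC1(C)CC[C@@H](O3)[C@]2(C)[C@@H](C3=O)C(C(=O)OC)=CC[C@@H]12
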